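**Retrosynthetic overview**
1. The target is cut at C11–C12 (a Julia–Kocienski olefin, later reduced with diimide) into the tetrazolyl sulfone of ent-drimenol (carbocycle, C1–C11) and a 6-formyl-1,2-dioxane (C12 plus the peroxide half); the methyl ester is unveiled last from a silyl-protected primary alcohol.
2. Rings A and B are made together, and first, by one auxiliary-controlled intramolecular Diels–Alder reaction of an acyclic trienoyl oxazolidinone: diene C5=C6–C7=C8, dienophile C9=C10, new bonds C5–C10 and C8–C9.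
3. Enabling feature: ring B (C5–C6–C7–C8–C9–C10) is a cyclohexene whose C9 carries the one-carbon arm C11, which at the acyl level activates C9=C10. The ring-A chain C1–C2–C3–C4 is a ready four-carbon tether from C10 to C5, and an E dienophile encodes the cis C11/angular-methyl relationship. A silyl group on C8 then moves the adduct olefin from C6=C7 to C7=C8 by protodesilylation.
4. The triene comes in two steps from 2,2-dimethylpent-4-enal: Horner–Wadsworth–Emmons dienylation, then hydroboration/B-alkyl Suzuki coupling with an (E)-β-iodo enoyl oxazolidinone.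
5. The dioxane ring is formed third, on the other fragment: syn-aldol (C2'', C3'), Sharpless epoxidation, perhydrolysis at the tertiary epoxide carbon (C6', inversion), 6-exo SN2 closure of the hydroperoxide onto a secondary mesylate (C3', inversion), then glycol cleavage to the aldehyde.

Key step: step 8

Locants used: carbocycle C1–C10 as in drimanes (C4 = gem-dimethyl carbon, C5 = ring-fusion CH, C10 = ring-fusion carbon with the angular methyl, C7=C8 = ring olefin with methyl on C8, C9 = ring carbon bearing the chain); C11–C12 = the CH2CH2 link; dioxane C3' (CH) and C6' (C–CH3); C2'' = ester α-carbon.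

Assumption: the target is taken as drawn, i.e. methyl (2S)-2-[(3S,6S)-1,2-dioxan-3-yl]propanoate carrying a trans-fused (1R,4aR,8aR) decalin (enantiomeric to the common drimane series). The alkene geometry of 33 is immaterial because that alkene is reduced.

**Carbocyclic fragment**

Step 1
Reactants: 1 but-2-yn-1-ol
Product: 2 (E)-3-[dimethyl(phenyl)silyl]but-2-en-1-ol
Conditions: PhMe2SiH, PtCl2 (cat.), XPhos, THF, 50 °C
Reagents that add atoms: dimethylphenylsilane, C[SiH](C)c1ccccc1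
Why: Platinum-catalysed syn-hydrosilylation of a propargylic alcohol should place silicon on the alkyne carbon remote from the hydroxyl with H cis to it, so that silicon ends trans and the methyl cis to CH2OH.

Step 2
Reactants: 2 (E)-3-[dimethyl(phenyl)silyl]but-2-en-1-ol
Product: 3 [(E)-4-bromobut-2-en-2-yl]dimethyl(phenyl)silane
Conditions: CBr4, PPh3, CH2Cl2, 0 °C
Reagents that add atoms: carbon tetrabromide, BrC(Br)(Br)Br
Why: Appel bromination of a primary allylic alcohol is an SN2 displacement at CH2 and should leave the vinylsilane geometry untouched.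

Step 3
Reactants: 3 [(E)-4-bromobut-2-en-2-yl]dimethyl(phenyl)silane
Product: 4 diethyl {(E)-3-[dimethyl(phenyl)silyl]but-2-en-1-yl}phosphonate
Conditions: P(OEt)3 (neat), 120 °C
Reagents that add atoms: triethyl phosphite, CCOP(OCC)OCC
Why: Michaelis–Arbuzov reaction of a primary allylic bromide; phosphorus should attack the unhindered CH2 terminus rather than the trisubstituted γ-carbon.

Step 4
Reactants: 4 diethyl {(E)-3-[dimethyl(phenyl)silyl]but-2-en-1-yl}phosphonate; 5 2,2-dimethylpent-4-enal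
Product: 6 [(2E,4E)-6,6-dimethylnona-2,4,8-trien-2-yl]dimethyl(phenyl)silane
Conditions: LiN(SiMe3)2, THF, −78 °C; then 5, −78 °C → rt
Reagents that add atoms: none
Why: Horner–Wadsworth–Emmons olefination of a non-enolisable α-quaternary aldehyde with an allylic phosphonate anion (α-attack) should give the new C5=C6 bond E, the vinylsilane geometry being carried through.

Step 5
Reactants: 7 but-2-ynoic acid
Product: 9 (E)-3-iodobut-2-enoic acid, via (Z)-3-iodobut-2-enoic acid 8 (not isolated)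
Conditions: 57% aq. HI, 90 °C; then neat, 130 °C (sealed tube); recrystallisation
Reagents that add atoms: hydrogen iodide, I
Why: Hydroiodination of the ynoic acid by anti addition gives the Z acid, which on heating should equilibrate to the more stable E isomer (iodine trans to the carboxyl) that the E dienophile requires.

Step 6
Reactants: 9 (E)-3-iodobut-2-enoic acid; 10 (R)-4-benzyloxazolidin-2-one
Product: 12 (R)-4-benzyl-3-[(E)-3-iodobut-2-enoyl]oxazolidin-2-one, via pivalic mixed anhydride 11 (not isolated)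
Conditions: PivCl, Et3N, THF, −20 °C; then LiCl, 10, −20 °C → rt
Reagents that add atoms: none
Why: Mixed-anhydride N-acylation of the oxazolidinone under LiCl/Et3N activation needs no strong base, so the E-β-iodo enoyl unit should be transferred unchanged.

Step 7
Reactants: 6 [(2E,4E)-6,6-dimethylnona-2,4,8-trien-2-yl]dimethyl(phenyl)silane; 12 (R)-4-benzyl-3-[(E)-3-iodobut-2-enoyl]oxazolidin-2-one
Product: 14 (R)-4-benzyl-3-{(2E,8E,10E)-11-[dimethyl(phenyl)silyl]-3,7,7-trimethyldodeca-2,8,10-trienoyl}oxazolidin-2-one, via B-alkyl-9-borabicyclononane 13 (not isolated)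
Conditions: 9-BBN-H, THF, 0 °C → rt; then 12, Pd(dppf)Cl2 (cat.), AsPh3, K3PO4 (aq.), DMF, rt
Reagents that add atoms: none
Why: B-alkyl Suzuki–Miyaura coupling: 9-BBN should hydroborate only the monosubstituted terminal alkene (anti-Markovnikov), and the alkylborane couples with the β-iodo enoyl imide with retention of the E geometry under mild aqueous phosphate that spares the imide.

Step 8
Reactants: 14 (R)-4-benzyl-3-{(2E,8E,10E)-11-[dimethyl(phenyl)silyl]-3,7,7-trimethyldodeca-2,8,10-trienoyl}oxazolidin-2-one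
Product: 15 (R)-4-benzyl-3-{[(1R,2R,4aR,8aR)-2-[dimethyl(phenyl)silyl]-2,5,5,8a-tetramethyl-1,2,4a,5,6,7,8,8a-octahydronaphthalen-1-yl]carbonyl}oxazolidin-2-one
Conditions: Me2AlCl (1.5 equiv), CH2Cl2, −30 → 0 °C
Reagents that add atoms: none
Why: Bidentate chelation of the two imide carbonyls by Me2AlCl gives a rigid, cationic s-cis acyl-oxazolidinone dienophile that the tethered diene should attack in a concerted, asynchronous intramolecular [4+2] cycloaddition, the C5–C10 bond (unsubstituted nucleophilic diene terminus to the β-carbon) running ahead of the C8–C9 bond; the polarity is matched because C8 carries the donor methyl. The closest known reaction type is the Me2AlCl-promoted intramolecular Diels–Alder reaction of (E)-deca-2,7,9-trienoyl oxazolidinones to trans-fused octahydronaphthalenes. Ring A closes through the C5–C10 bond as a six-membered ring over the four-carbon tether C1–C4 in a chair-like arrangement (helped by the C4 gem-dimethyl group), and ring B closes through the C8–C9 bond as the cyclohexene of the [4+2] addition. C9 and C10 are set relative to each other by the E dienophile (suprafacial addition, C11 cis to the angular methyl); C5 by the endo transition state with the acyl group under the diene and the tether exo (trans ring fusion); the absolute configuration of all three by attack on the Cα-Re face anti to the benzyl group of the (R)-auxiliary; and the throw-away centre C8 by the 10E diene geometry (silicon outside, hence cis to C11). The step needs endo over exo and Re over Si selectivity and cycloaddition ahead of ionic side reactions; the chelate, the defined E,E,E geometry, the intramolecularity and the low temperature should secure this, and the outside silyl group points away from the dienophile in the transition state.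

Step 9
Reactants: 15 (R)-4-benzyl-3-{[(1R,2R,4aR,8aR)-2-[dimethyl(phenyl)silyl]-2,5,5,8a-tetramethyl-1,2,4a,5,6,7,8,8a-octahydronaphthalen-1-yl]carbonyl}oxazolidin-2-one
Product: 16 (R)-4-benzyl-3-{[(1R,4aR,8aR)-2,5,5,8a-tetramethyl-1,4,4a,5,6,7,8,8a-octahydronaphthalen-1-yl]carbonyl}oxazolidin-2-one
Conditions: CF3CO2H, CH2Cl2, 0 °C
Reagents that add atoms: none
Why: Protodesilylation of the allylsilane in the SE2' sense: protonation at C6 anti to the pseudo-axial C8–Si bond and loss of silicon from the β-silyl cation should move the double bond regiospecifically to C7=C8 and erase the temporary C8 centre.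

Step 10
Reactants: 16 (R)-4-benzyl-3-{[(1R,4aR,8aR)-2,5,5,8a-tetramethyl-1,4,4a,5,6,7,8,8a-octahydronaphthalen-1-yl]carbonyl}oxazolidin-2-one
Product: 17 [(1R,4aR,8aR)-2,5,5,8a-tetramethyl-1,4,4a,5,6,7,8,8a-octahydronaphthalen-1-yl]methanol (ent-drimenol)
Conditions: LiBH4, MeOH (1 equiv), Et2O, 0 °C
Reagents that add atoms: none
Why: Reductive cleavage of the N-acyl oxazolidinone by hydride attack on the exocyclic carbonyl should release the primary alcohol and the intact auxiliary; C9 keeps its configuration, which is also the thermodynamically preferred equatorial one.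

Step 11
Reactants: 17 [(1R,4aR,8aR)-2,5,5,8a-tetramethyl-1,4,4a,5,6,7,8,8a-octahydronaphthalen-1-yl]methanol
Product: 18 1-phenyl-5-({[(1R,4aR,8aR)-2,5,5,8a-tetramethyl-1,4,4a,5,6,7,8,8a-octahydronaphthalen-1-yl]methyl}sulfanyl)-1H-tetrazole
Conditions: 1-phenyl-1H-tetrazole-5-thiol, PPh3, DIAD, THF, 0 °C → rt
Reagents that add atoms: 1-phenyl-1H-tetrazole-5-thiol, Sc1nnnn1-c1ccccc1
Why: Mitsunobu thioetherification of the primary alcohol (SN2 at CH2 by the acidic tetrazole thiol); no stereocentre is involved.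

Step 12
Reactants: 18 1-phenyl-5-({[(1R,4aR,8aR)-2,5,5,8a-tetramethyl-1,4,4a,5,6,7,8,8a-octahydronaphthalen-1-yl]methyl}sulfanyl)-1H-tetrazole
Product: 19 1-phenyl-5-({[(1R,4aR,8aR)-2,5,5,8a-tetramethyl-1,4,4a,5,6,7,8,8a-octahydronaphthalen-1-yl]methyl}sulfonyl)-1H-tetrazole
Conditions: (NH4)6Mo7O24·4H2O (cat.), 30% H2O2, EtOH, 0 °C → rt
Reagents that add atoms: hydrogen peroxide, OO
Why: Molybdate-catalysed peroxide oxidation of sulfide to sulfone should be chemoselective for sulfur over the trisubstituted ring alkene.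

**Dioxane fragment**

Step 13
Reactants: 20 geranyl acetate
Product: 21 (2E)-3-methyl-6-oxohex-2-en-1-yl acetate
Conditions: O3 (1 equiv), CH2Cl2, pyridine, −78 °C; then Me2S
Reagents that add atoms: ozone, [O-][O+]=O
Why: Selective ozonolysis: ozone should attack the electron-rich terminal trisubstituted alkene much faster than the alkene deactivated by the allylic acetate.

Step 14
Reactants: 21 (2E)-3-methyl-6-oxohex-2-en-1-yl acetate; 22 (S)-4-benzyl-3-propanoyloxazolidin-2-one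
Product: 24 (S)-4-benzyl-3-[(2S,3R,6E)-8-acetoxy-3-hydroxy-2,6-dimethyloct-6-enoyl]oxazolidin-2-one, via dibutylboron (Z)-enolate 23 (not isolated)
Conditions: Bu2BOTf, iPr2NEt, CH2Cl2, −78 → 0 °C; then 21, −78 → 0 °C; pH 7 buffer, MeOH, H2O2, 0 °C
Reagents that add atoms: none
Why: Evans syn-aldol: the boron (Z)-enolate should react through a chair-like, dipole-minimised transition state on the face opposite to the benzyl group, setting C2'' (S) and the carbinol carbon (R) together.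

Step 15
Reactants: 24 (S)-4-benzyl-3-[(2S,3R,6E)-8-acetoxy-3-hydroxy-2,6-dimethyloct-6-enoyl]oxazolidin-2-one
Product: 25 (2E,6R,7R)-6,8-dihydroxy-3,7-dimethyloct-2-en-1-yl acetate
Conditions: NaBH4, THF/H2O, 0 °C → rt
Reagents that add atoms: none
Why: Borohydride in wet THF should cleave the activated exocyclic imide carbonyl reductively to the primary alcohol faster than it touches the acetate; no stereocentre is affected.

Step 16
Reactants: 25 (2E,6R,7R)-6,8-dihydroxy-3,7-dimethyloct-2-en-1-yl acetate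
Product: 26 (2E,6R,7R)-8-[(tert-butyldiphenylsilyl)oxy]-6-hydroxy-3,7-dimethyloct-2-en-1-yl acetate
Conditions: t-BuPh2SiCl, imidazole, CH2Cl2, 0 °C
Reagents that add atoms: tert-butyl(chloro)diphenylsilane, CC(C)(C)[Si](Cl)(c1ccccc1)c1ccccc1
Why: Selective silylation of the less hindered primary hydroxyl of the 1,3-diol by the bulky silyl chloride.

Step 17
Reactants: 26 (2E,6R,7R)-8-[(tert-butyldiphenylsilyl)oxy]-6-hydroxy-3,7-dimethyloct-2-en-1-yl acetate
Product: 27 (2E,6R,7R)-8-[(tert-butyldiphenylsilyl)oxy]-3,7-dimethyl-6-[(methylsulfonyl)oxy]oct-2-en-1-yl acetate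
Conditions: MsCl, Et3N, CH2Cl2, 0 °C
Reagents that add atoms: methanesulfonyl chloride, CS(=O)(=O)Cl
Why: Sulfonylation of the remaining secondary alcohol with retention (O–S bond formation) prepares the later SN2 inversion; the non-participating silyl ether avoids anchimeric assistance.

Step 18
Reactants: 27 (2E,6R,7R)-8-[(tert-butyldiphenylsilyl)oxy]-3,7-dimethyl-6-[(methylsulfonyl)oxy]oct-2-en-1-yl acetate
Product: 28 (2R,3R,6E)-1-[(tert-butyldiphenylsilyl)oxy]-8-hydroxy-2,6-dimethyloct-6-en-3-yl methanesulfonate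
Conditions: K2CO3 (cat.), MeOH, 0 °C
Reagents that add atoms: none
Why: Zemplén-type transesterification should remove the acetate while the secondary mesylate and the silyl ether stay inert at 0 °C.

Step 19
Reactants: 28 (2R,3R,6E)-1-[(tert-butyldiphenylsilyl)oxy]-8-hydroxy-2,6-dimethyloct-6-en-3-yl methanesulfonate
Product: 29 (2R,3R)-1-[(tert-butyldiphenylsilyl)oxy]-5-[(2S,3S)-3-(hydroxymethyl)-2-methyloxiran-2-yl]-2-methylpentan-3-yl methanesulfonate
Conditions: Ti(OiPr)4, L-(+)-diethyl tartrate, t-BuOOH, 4 Å molecular sieves, CH2Cl2, −20 °C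
Reagents that add atoms: tert-butyl hydroperoxide, CC(C)(C)OO
Why: Sharpless asymmetric epoxidation: with L-(+)-tartrate the E-trisubstituted allylic alcohol should be epoxidised on the face that gives the (2S,3S)-epoxy alcohol, under reagent control and independent of the remote centres.

Step 20
Reactants: 29 (2R,3R)-1-[(tert-butyldiphenylsilyl)oxy]-5-[(2S,3S)-3-(hydroxymethyl)-2-methyloxiran-2-yl]-2-methylpentan-3-yl methanesulfonate
Product: 30 (2R,3R,6R,7S)-1-[(tert-butyldiphenylsilyl)oxy]-6-hydroperoxy-7,8-dihydroxy-2,6-dimethyloctan-3-yl methanesulfonate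
Conditions: H2O2 (anhydrous, in Et2O, excess), H3PMo12O40 (cat.), Et2O, rt
Reagents that add atoms: hydrogen peroxide, OO
Why: Acid-catalysed perhydrolysis of the epoxide: H2O2 should open the activated oxirane at the tertiary carbon (Markovnikov, away from the inductively deactivated carbinol-bearing carbon) from the back side, so the tertiary C–OOH centre C6' is set with inversion.

Step 21
Reactants: 30 (2R,3R,6R,7S)-1-[(tert-butyldiphenylsilyl)oxy]-6-hydroperoxy-7,8-dihydroxy-2,6-dimethyloctan-3-yl methanesulfonate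
Product: 31 (1S)-1-[(3R,6S)-6-{(2R)-1-[(tert-butyldiphenylsilyl)oxy]propan-2-yl}-3-methyl-1,2-dioxan-3-yl]ethane-1,2-diol
Conditions: KOtBu (1.05 equiv), 18-crown-6, THF, 0 °C
Reagents that add atoms: none
Why: 6-exo-tet intramolecular SN2 alkylation of the hydroperoxide anion (the only site acidic enough for one equivalent of base) by the secondary mesylate should close the 1,2-dioxane with inversion at C3', placing the C3' side chain cis to the C6' carbinol arm.

Step 22
Reactants: 31 (1S)-1-[(3R,6S)-6-{(2R)-1-[(tert-butyldiphenylsilyl)oxy]propan-2-yl}-3-methyl-1,2-dioxan-3-yl]ethane-1,2-diol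
Product: 32 (3R,6S)-6-{(2R)-1-[(tert-butyldiphenylsilyl)oxy]propan-2-yl}-3-methyl-1,2-dioxane-3-carbaldehyde
Conditions: NaIO4, THF/H2O (pH 7), 0 °C → rt
Reagents that add atoms: none
Why: Periodate glycol cleavage removes the extra carbon and unveils the non-enolisable α-peroxy aldehyde; dialkyl peroxides are inert to NaIO4.

**Union and endgame**

Step 23
Reactants: 19 1-phenyl-5-({[(1R,4aR,8aR)-2,5,5,8a-tetramethyl-1,4,4a,5,6,7,8,8a-octahydronaphthalen-1-yl]methyl}sulfonyl)-1H-tetrazole; 32 (3R,6S)-6-{(2R)-1-[(tert-butyldiphenylsilyl)oxy]propan-2-yl}-3-methyl-1,2-dioxane-3-carbaldehyde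
Product: 33 tert-butyl{[(2R)-2-[(3S,6R)-6-methyl-6-{(E)-2-[(1R,4aR,8aR)-2,5,5,8a-tetramethyl-1,4,4a,5,6,7,8,8a-octahydronaphthalen-1-yl]ethenyl}-1,2-dioxan-3-yl]propyl]oxy}diphenylsilane
Conditions: KN(SiMe3)2, DME, −78 °C; then 32, −78 °C → rt
Reagents that add atoms: none
Why: Julia–Kocienski olefination: addition of the metalated tetrazolyl sulfone to the non-enolisable aldehyde, Smiles rearrangement and loss of SO2 and aryloxide should give the C11=C12 alkene (E expected), while the hindered dialkyl peroxide and silyl ether tolerate the pre-formed sulfonyl anion at −78 °C.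

Step 24
Reactants: 33 tert-butyl{[(2R)-2-[(3S,6R)-6-methyl-6-{(E)-2-[(1R,4aR,8aR)-2,5,5,8a-tetramethyl-1,4,4a,5,6,7,8,8a-octahydronaphthalen-1-yl]ethenyl}-1,2-dioxan-3-yl]propyl]oxy}diphenylsilane
Product: 34 tert-butyl{[(2R)-2-[(3S,6S)-6-methyl-6-{2-[(1R,4aR,8aR)-2,5,5,8a-tetramethyl-1,4,4a,5,6,7,8,8a-octahydronaphthalen-1-yl]ethyl}-1,2-dioxan-3-yl]propyl]oxy}diphenylsilane
Conditions: 2-nitrobenzenesulfonohydrazide, Et3N, CH2Cl2, rt (repeated charges)
Reagents that add atoms: none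
Why: Diimide reduction: concerted syn transfer of H2 to the 1,2-disubstituted alkene should be much faster than to the trisubstituted ring alkene, and diimide does not reduce the O–O bond.

Step 25
Reactants: 34 tert-butyl{[(2R)-2-[(3S,6S)-6-methyl-6-{2-[(1R,4aR,8aR)-2,5,5,8a-tetramethyl-1,4,4a,5,6,7,8,8a-octahydronaphthalen-1-yl]ethyl}-1,2-dioxan-3-yl]propyl]oxy}diphenylsilane
Product: 35 (2R)-2-[(3S,6S)-6-methyl-6-{2-[(1R,4aR,8aR)-2,5,5,8a-tetramethyl-1,4,4a,5,6,7,8,8a-octahydronaphthalen-1-yl]ethyl}-1,2-dioxan-3-yl]propan-1-ol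
Conditions: Bu4NF, AcOH, THF, 0 °C → rt
Reagents that add atoms: none
Why: Fluoride-mediated Si–O cleavage under acetic acid buffering; at this oxidation level no base-sensitive C–H flanks the peroxide.

Step 26
Reactants: 35 (2R)-2-[(3S,6S)-6-methyl-6-{2-[(1R,4aR,8aR)-2,5,5,8a-tetramethyl-1,4,4a,5,6,7,8,8a-octahydronaphthalen-1-yl]ethyl}-1,2-dioxan-3-yl]propan-1-ol
Product: 37 (2S)-2-[(3S,6S)-6-methyl-6-{2-[(1R,4aR,8aR)-2,5,5,8a-tetramethyl-1,4,4a,5,6,7,8,8a-octahydronaphthalen-1-yl]ethyl}-1,2-dioxan-3-yl]propanoic acid, via aldehyde 36 (not isolated)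
Conditions: TEMPO (cat.), PhI(OAc)2, MeCN/H2O, rt
Reagents that add atoms: water, O
Why: Oxoammonium (TEMPO/PhI(OAc)2) oxidation of the primary alcohol to the aldehyde and, through its hydrate, to the acid under near-neutral conditions should avoid epimerisation or β-elimination at the α-methyl β-peroxy aldehyde stage and leave alkene and peroxide untouched.

Step 27
Reactants: 37 (2S)-2-[(3S,6S)-6-methyl-6-{2-[(1R,4aR,8aR)-2,5,5,8a-tetramethyl-1,4,4a,5,6,7,8,8a-octahydronaphthalen-1-yl]ethyl}-1,2-dioxan-3-yl]propanoic acid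
Product: 38 methyl (2S)-2-[(3S,6S)-6-methyl-6-{2-[(1R,4aR,8aR)-2,5,5,8a-tetramethyl-1,4,4a,5,6,7,8,8a-octahydronaphthalen-1-yl]ethyl}-1,2-dioxan-3-yl]propanoate (CNP0124238.1)
Conditions: Me3SiCHN2, MeOH/toluene, 0 °C
Reagents that add atoms: trimethylsilyldiazomethane, C[Si](C)(C)C=[N+]=[N-]
Why: Diazoalkane O-methylation of the carboxylic acid under neutral conditions, so the base-labile β-peroxy ester is never exposed to alkoxide.

**Compound list**
1 | but-2-yn-1-ol | CC#CCO | starting material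
2 | (E)-3-[dimethyl(phenyl)silyl]but-2-en-1-ol | OC/C=C(\C)[Si](C)(C)c1ccccc1 | intermediate
3 | [(E)-4-bromobut-2-en-2-yl]dimethyl(phenyl)silane | BrC/C=C(\C)[Si](C)(C)c1ccccc1 | intermediate
4 | diethyl {(E)-3-[dimethyl(phenyl)silyl]but-2-en-1-yl}phosphonate | CCOP(=O)(OCC)C/C=C(\C)[Si](C)(C)c1ccccc1 | intermediate
5 | 2,2-dimethylpent-4-enal | C=CCC(C)(C)C=O | starting material
6 | [(2E,4E)-6,6-dimethylnona-2,4,8-trien-2-yl]dimethyl(phenyl)silane | C=CCC(C)(C)/C=C/C=C(\C)[Si](C)(C)c1ccccc1 | intermediate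
7 | but-2-ynoic acid | CC#CC(=O)O | starting material
8 | (Z)-3-iodobut-2-enoic acid | C/C(I)=C/C(=O)O | intermediate (not isolated)
9 | (E)-3-iodobut-2-enoic acid | C/C(I)=C\C(=O)O | intermediate
10 | (R)-4-benzyloxazolidin-2-one | O=C1OC[C@@H](Cc2ccccc2)N1 | starting material
11 | (E)-3-iodobut-2-enoic pivalic anhydride | C/C(I)=C\C(=O)OC(=O)C(C)(C)C | intermediate (not isolated)
12 | (R)-4-benzyl-3-[(E)-3-iodobut-2-enoyl]oxazolidin-2-one | C/C(I)=C\C(=O)N1[C@H](Cc2ccccc2)COC1=O | intermediate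
13 | 9-{(5E,7E)-8-[dimethyl(phenyl)silyl]-4,4-dimethylnona-5,7-dien-1-yl}-9-borabicyclo[3.3.1]nonane | C[Si](C)(c1ccccc1)/C(C)=C/C=C/C(C)(C)CCCB1C2CCCC1CCC2 | intermediate (not isolated)
14 | (R)-4-benzyl-3-{(2E,8E,10E)-11-[dimethyl(phenyl)silyl]-3,7,7-trimethyldodeca-2,8,10-trienoyl}oxazolidin-2-one | O=C(/C=C(\C)CCCC(C)(C)/C=C/C=C(\C)[Si](C)(C)c1ccccc1)N1[C@H](Cc2ccccc2)COC1=O | intermediate
15 | (R)-4-benzyl-3-{[(1R,2R,4aR,8aR)-2-[dimethyl(phenyl)silyl]-2,5,5,8a-tetramethyl-1,2,4a,5,6,7,8,8a-octahydronaphthalen-1-yl]carbonyl}oxazolidin-2-one | O=C(N1[C@H](Cc2ccccc2)COC1=O)[C@@H]1[C@](C)([Si](C)(C)c2ccccc2)C=C[C@@H]2C(C)(C)CCC[C@@]12C | intermediate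
16 | (R)-4-benzyl-3-{[(1R,4aR,8aR)-2,5,5,8a-tetramethyl-1,4,4a,5,6,7,8,8a-octahydronaphthalen-1-yl]carbonyl}oxazolidin-2-one | O=C(N1[C@H](Cc2ccccc2)COC1=O)[C@@H]1C(C)=CC[C@@H]2C(C)(C)CCC[C@@]12C | intermediate
17 | [(1R,4aR,8aR)-2,5,5,8a-tetramethyl-1,4,4a,5,6,7,8,8a-octahydronaphthalen-1-yl]methanol (ent-drimenol) | OC[C@@H]1C(C)=CC[C@@H]2C(C)(C)CCC[C@@]12C | intermediate
18 | 1-phenyl-5-({[(1R,4aR,8aR)-2,5,5,8a-tetramethyl-1,4,4a,5,6,7,8,8a-octahydronaphthalen-1-yl]methyl}sulfanyl)-1H-tetrazole | c1ccc(cc1)-n1nnnc1SC[C@@H]1C(C)=CC[C@@H]2C(C)(C)CCC[C@@]12C | intermediate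
19 | 1-phenyl-5-({[(1R,4aR,8aR)-2,5,5,8a-tetramethyl-1,4,4a,5,6,7,8,8a-octahydronaphthalen-1-yl]methyl}sulfonyl)-1H-tetrazole | O=S(=O)(C[C@@H]1C(C)=CC[C@@H]2C(C)(C)CCC[C@@]12C)c1nnnn1-c1ccccc1 | intermediate
20 | geranyl acetate | CC(C)=CCC/C(C)=C/COC(C)=O | starting material
21 | (2E)-3-methyl-6-oxohex-2-en-1-yl acetate | O=CCC/C(C)=C/COC(C)=O | intermediate
22 | (S)-4-benzyl-3-propanoyloxazolidin-2-one | CCC(=O)N1[C@@H](Cc2ccccc2)COC1=O | starting material
23 | dibutylboron (Z)-enolate of 22 | C/C=C(\OB(CCCC)CCCC)N1[C@@H](Cc2ccccc2)COC1=O | intermediate (not isolated)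
24 | (S)-4-benzyl-3-[(2S,3R,6E)-8-acetoxy-3-hydroxy-2,6-dimethyloct-6-enoyl]oxazolidin-2-one | O=C1OC[C@H](Cc2ccccc2)N1C(=O)[C@@H](C)[C@H](O)CC/C(C)=C/COC(C)=O | intermediate
25 | (2E,6R,7R)-6,8-dihydroxy-3,7-dimethyloct-2-en-1-yl acetate | OC[C@@H](C)[C@H](O)CC/C(C)=C/COC(C)=O | intermediate
26 | (2E,6R,7R)-8-[(tert-butyldiphenylsilyl)oxy]-6-hydroxy-3,7-dimethyloct-2-en-1-yl acetate | CC(C)(C)[Si](c1ccccc1)(c1ccccc1)OC[C@@H](C)[C@H](O)CC/C(C)=C/COC(C)=O | intermediate
27 | (2E,6R,7R)-8-[(tert-butyldiphenylsilyl)oxy]-3,7-dimethyl-6-[(methylsulfonyl)oxy]oct-2-en-1-yl acetate | CC(C)(C)[Si](c1ccccc1)(c1ccccc1)OC[C@@H](C)[C@H](OS(C)(=O)=O)CC/C(C)=C/COC(C)=O | intermediate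
28 | (2R,3R,6E)-1-[(tert-butyldiphenylsilyl)oxy]-8-hydroxy-2,6-dimethyloct-6-en-3-yl methanesulfonate | CC(C)(C)[Si](c1ccccc1)(c1ccccc1)OC[C@@H](C)[C@H](OS(C)(=O)=O)CC/C(C)=C/CO | intermediate
29 | (2R,3R)-1-[(tert-butyldiphenylsilyl)oxy]-5-[(2S,3S)-3-(hydroxymethyl)-2-methyloxiran-2-yl]-2-methylpentan-3-yl methanesulfonate | CC(C)(C)[Si](c1ccccc1)(c1ccccc1)OC[C@@H](C)[C@H](OS(C)(=O)=O)CC[C@]1(C)O[C@H]1CO | intermediate
30 | (2R,3R,6R,7S)-1-[(tert-butyldiphenylsilyl)oxy]-6-hydroperoxy-7,8-dihydroxy-2,6-dimethyloctan-3-yl methanesulfonate | CC(C)(C)[Si](c1ccccc1)(c1ccccc1)OC[C@@H](C)[C@H](OS(C)(=O)=O)CC[C@@](C)(OO)[C@@H](O)CO | intermediate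
31 | (1S)-1-[(3R,6S)-6-{(2R)-1-[(tert-butyldiphenylsilyl)oxy]propan-2-yl}-3-methyl-1,2-dioxan-3-yl]ethane-1,2-diol | CC(C)(C)[Si](c1ccccc1)(c1ccccc1)OC[C@@H](C)[C@@H]1CC[C@](C)([C@@H](O)CO)OO1 | intermediate
32 | (3R,6S)-6-{(2R)-1-[(tert-butyldiphenylsilyl)oxy]propan-2-yl}-3-methyl-1,2-dioxane-3-carbaldehyde | CC(C)(C)[Si](c1ccccc1)(c1ccccc1)OC[C@@H](C)[C@@H]1CC[C@](C)(C=O)OO1 | intermediate
33 | tert-butyl{[(2R)-2-[(3S,6R)-6-methyl-6-{(E)-2-[(1R,4aR,8aR)-2,5,5,8a-tetramethyl-1,4,4a,5,6,7,8,8a-octahydronaphthalen-1-yl]ethenyl}-1,2-dioxan-3-yl]propyl]oxy}diphenylsilane | CC(C)(C)[Si](c1ccccc1)(c1ccccc1)OC[C@@H](C)[C@@H]1CC[C@](C)(/C=C/[C@@H]2C(C)=CC[C@@H]3C(C)(C)CCC[C@@]23C)OO1 | intermediate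
34 | tert-butyl{[(2R)-2-[(3S,6S)-6-methyl-6-{2-[(1R,4aR,8aR)-2,5,5,8a-tetramethyl-1,4,4a,5,6,7,8,8a-octahydronaphthalen-1-yl]ethyl}-1,2-dioxan-3-yl]propyl]oxy}diphenylsilane | CC(C)(C)[Si](c1ccccc1)(c1ccccc1)OC[C@@H](C)[C@@H]1CC[C@](C)(CC[C@@H]2C(C)=CC[C@@H]3C(C)(C)CCC[C@@]23C)OO1 | intermediate
35 | (2R)-2-[(3S,6S)-6-methyl-6-{2-[(1R,4aR,8aR)-2,5,5,8a-tetramethyl-1,4,4a,5,6,7,8,8a-octahydronaphthalen-1-yl]ethyl}-1,2-dioxan-3-yl]propan-1-ol | OC[C@@H](C)[C@@H]1CC[C@](C)(CC[C@@H]2C(C)=CC[C@@H]3C(C)(C)CCC[C@@]23C)OO1 | intermediate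
36 | (2S)-2-[(3S,6S)-6-methyl-6-{2-[(1R,4aR,8aR)-2,5,5,8a-tetramethyl-1,4,4a,5,6,7,8,8a-octahydronaphthalen-1-yl]ethyl}-1,2-dioxan-3-yl]propanal | O=C[C@@H](C)[C@@H]1CC[C@](C)(CC[C@@H]2C(C)=CC[C@@H]3C(C)(C)CCC[C@@]23C)OO1 | intermediate (not isolated)
37 | (2S)-2-[(3S,6S)-6-methyl-6-{2-[(1R,4aR,8aR)-2,5,5,8a-tetramethyl-1,4,4a,5,6,7,8,8a-octahydronaphthalen-1-yl]ethyl}-1,2-dioxan-3-yl]propanoic acid | OC(=O)[C@@H](C)[C@@H]1CC[C@](C)(CC[C@@H]2C(C)=CC[C@@H]3C(C)(C)CCC[C@@]23C)OO1 | intermediate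
38 | methyl (2S)-2-[(3S,6S)-6-methyl-6-{2-[(1R,4aR,8aR)-2,5,5,8a-tetramethyl-1,4,4a,5,6,7,8,8a-octahydronaphthalen-1-yl]ethyl}-1,2-dioxan-3-yl]propanoate | COC(=O)[C@@H](C)[C@@H]1CC[C@](C)(CC[C@@H]2C(C)=CC[C@@H]3C(C)(C)CCC[C@@]23C)OO1 | target

**Step count**
Total steps: 27. Longest linear sequence: 15 steps (steps 1, 2, 3, 4, 7, 8, 9, 10, 11, 12, then 23–27; the dioxane branch, steps 13–22 then 23–27, is equally long).

**Steps most likely to fail**

1. Step 8 (intramolecular Diels–Alder). Both new bonds are made at fully substituted carbons and the inside methyl on C8 hampers the s-cis diene conformation, so the cycloaddition may be too slow. It may then be outrun by ionic side reactions of the electron-rich silyl diene under the aluminium Lewis acid (premature protodesilylation, oligomerisation), or leak through the exo transition state to the cis ring fusion. Fallback, setting out from 14 and returning at 17: the activation and the source of asymmetry are changed from auxiliary/chelate control to catalyst control on an enal. 14 is reduced at −78 °C (i-Bu2AlH, CH2Cl2) to (2E,8E,10E)-11-[dimethyl(phenyl)silyl]-3,7,7-trimethyldodeca-2,8,10-trien-1-ol F1, which is oxidised (MnO2, CH2Cl2) to (2E,8E,10E)-11-[dimethyl(phenyl)silyl]-3,7,7-trimethyldodeca-2,8,10-trienal F2. This is cyclised by a catalytic enantioselective intramolecular Diels–Alder reaction of the trienal with a triflimide-activated chiral B-aryl oxazaborolidinium catalyst (CH2Cl2, −78 → −20 °C; catalyst enantiomer chosen for Cα-Re attack) to (1R,2R,4aR,8aR)-2-[dimethyl(phenyl)silyl]-2,5,5,8a-tetramethyl-1,2,4a,5,6,7,8,8a-octahydronaphthalene-1-carbaldehyde F3. NaBH4 reduction gives [(1R,2R,4aR,8aR)-2-[dimethyl(phenyl)silyl]-2,5,5,8a-tetramethyl-1,2,4a,5,6,7,8,8a-octahydronaphthalen-1-yl]methanol F4, and protodesilylation (CF3CO2H, CH2Cl2, then K2CO3/MeOH) returns 17.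

2. Step 20 (perhydrolysis at the tertiary epoxide carbon). Ionisation of the tertiary C–O bond ahead of attack may erode the configuration at C6', and opening at the other epoxide carbon or acid-induced loss of the mesylate or silyl group may compete. Fallback, setting out from 26 and returning at 31: the roles are inverted so that the tertiary C–O bond is made intramolecularly. 2-Methoxypropan-2-yl hydroperoxide F5 is prepared by ozonolysis of 2,3-dimethylbut-2-ene in MeOH/CH2Cl2. 26 is converted (Tf2O, 2,6-lutidine, CH2Cl2, −78 °C) to (2E,6R,7R)-8-[(tert-butyldiphenylsilyl)oxy]-3,7-dimethyl-6-{[(trifluoromethyl)sulfonyl]oxy}oct-2-en-1-yl acetate F6 and displaced with inversion by F5 (CsOH·H2O, DMF, 0 °C) to (2E,6S,7R)-8-[(tert-butyldiphenylsilyl)oxy]-6-[(2-methoxypropan-2-yl)peroxy]-3,7-dimethyloct-2-en-1-yl acetate F7. Acetate removal (K2CO3, MeOH) gives (2E,6S,7R)-8-[(tert-butyldiphenylsilyl)oxy]-6-[(2-methoxypropan-2-yl)peroxy]-3,7-dimethyloct-2-en-1-ol F8, and Sharpless epoxidation as in step 19 gives [(2S,3S)-3-{(3S,4R)-5-[(tert-butyldiphenylsilyl)oxy]-3-[(2-methoxypropan-2-yl)peroxy]-4-methylpentyl}-3-methyloxiran-2-yl]methanol F9. Camphorsulfonic acid in wet CH2Cl2 then hydrolyses the peroxyketal and lets the free hydroperoxide open the epoxide 6-exo at the tertiary carbon with inversion, giving 31.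

3. Step 23 (Julia–Kocienski union). Addition of the hindered, β-branched sulfonyl carbanion to the neopentyl-type aldehyde may be sluggish, leaving time for self-condensation of the metalated sulfone or base-induced degradation of the peroxide. Fallback, setting out from 17 and returning at 34: the carbanion is changed to a non-stabilised phosphorus ylide. 17 is converted (I2, PPh3, imidazole, CH2Cl2) to (1R,4aR,8aR)-1-(iodomethyl)-2,5,5,8a-tetramethyl-1,4,4a,5,6,7,8,8a-octahydronaphthalene F10 and heated with PPh3 (MeCN, 90 °C) to give triphenyl{[(1R,4aR,8aR)-2,5,5,8a-tetramethyl-1,4,4a,5,6,7,8,8a-octahydronaphthalen-1-yl]methyl}phosphonium iodide F11. Its ylide (NaN(SiMe3)2, THF, −78 °C) undergoes Wittig olefination with 32 to give tert-butyl{[(2R)-2-[(3S,6R)-6-methyl-6-{(Z)-2-[(1R,4aR,8aR)-2,5,5,8a-tetramethyl-1,4,4a,5,6,7,8,8a-octahydronaphthalen-1-yl]ethenyl}-1,2-dioxan-3-yl]propyl]oxy}diphenylsilane F12, which is reduced with diimide under the conditions of step 24 to give 34.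

**Further compounds**
F1 | step 8 | (2E,8E,10E)-11-[dimethyl(phenyl)silyl]-3,7,7-trimethyldodeca-2,8,10-trien-1-ol | OC/C=C(\C)CCCC(C)(C)/C=C/C=C(\C)[Si](C)(C)c1ccccc1
F2 | step 8 | (2E,8E,10E)-11-[dimethyl(phenyl)silyl]-3,7,7-trimethyldodeca-2,8,10-trienal | O=C/C=C(\C)CCCC(C)(C)/C=C/C=C(\C)[Si](C)(C)c1ccccc1
F3 | step 8 | (1R,2R,4aR,8aR)-2-[dimethyl(phenyl)silyl]-2,5,5,8a-tetramethyl-1,2,4a,5,6,7,8,8a-octahydronaphthalene-1-carbaldehyde | O=C[C@@H]1[C@](C)([Si](C)(C)c2ccccc2)C=C[C@@H]2C(C)(C)CCC[C@@]12C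
F4 | step 8 | [(1R,2R,4aR,8aR)-2-[dimethyl(phenyl)silyl]-2,5,5,8a-tetramethyl-1,2,4a,5,6,7,8,8a-octahydronaphthalen-1-yl]methanol | OC[C@@H]1[C@](C)([Si](C)(C)c2ccccc2)C=C[C@@H]2C(C)(C)CCC[C@@]12C
F5 | step 20 | 2-methoxypropan-2-yl hydroperoxide | COC(C)(C)OO
F6 | step 20 | (2E,6R,7R)-8-[(tert-butyldiphenylsilyl)oxy]-3,7-dimethyl-6-{[(trifluoromethyl)sulfonyl]oxy}oct-2-en-1-yl acetate | CC(C)(C)[Si](c1ccccc1)(c1ccccc1)OC[C@@H](C)[C@H](OS(=O)(=O)C(F)(F)F)CC/C(C)=C/COC(C)=O
F7 | step 20 | (2E,6S,7R)-8-[(tert-butyldiphenylsilyl)oxy]-6-[(2-methoxypropan-2-yl)peroxy]-3,7-dimethyloct-2-en-1-yl acetate | CC(C)(C)[Si](c1ccccc1)(c1ccccc1)OC[C@@H](C)[C@@H](OOC(C)(C)OC)CC/C(C)=C/COC(C)=O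
F8 | step 20 | (2E,6S,7R)-8-[(tert-butyldiphenylsilyl)oxy]-6-[(2-methoxypropan-2-yl)peroxy]-3,7-dimethyloct-2-en-1-ol | CC(C)(C)[Si](c1ccccc1)(c1ccccc1)OC[C@@H](C)[C@@H](OOC(C)(C)OC)CC/C(C)=C/CO
F9 | step 20 | [(2S,3S)-3-{(3S,4R)-5-[(tert-butyldiphenylsilyl)oxy]-3-[(2-methoxypropan-2-yl)peroxy]-4-methylpentyl}-3-methyloxiran-2-yl]methanol | CC(C)(C)[Si](c1ccccc1)(c1ccccc1)OC[C@@H](C)[C@@H](OOC(C)(C)OC)CC[C@]1(C)O[C@H]1CO
F10 | step 23 | (1R,4aR,8aR)-1-(iodomethyl)-2,5,5,8a-tetramethyl-1,4,4a,5,6,7,8,8a-octahydronaphthalene | IC[C@@H]1C(C)=CC[C@@H]2C(C)(C)CCC[C@@]12C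
F11 | step 23 | triphenyl{[(1R,4aR,8aR)-2,5,5,8a-tetramethyl-1,4,4a,5,6,7,8,8a-octahydronaphthalen-1-yl]methyl}phosphonium iodide | [I-].c1ccccc1[P+](c1ccccc1)(c1ccccc1)C[C@@H]1C(C)=CC[C@@H]2C(C)(C)CCC[C@@]12C
F12 | step 23 | tert-butyl{[(2R)-2-[(3S,6R)-6-methyl-6-{(Z)-2-[(1R,4aR,8aR)-2,5,5,8a-tetramethyl-1,4,4a,5,6,7,8,8a-octahydronaphthalen-1-yl]ethenyl}-1,2-dioxan-3-yl]propyl]oxy}diphenylsilane | CC(C)(C)[Si](c1ccccc1)(c1ccccc1)OC[C@@H](C)[C@@H]1CC[C@](C)(/C=C\[C@@H]2C(C)=CC[C@@H]3C(C)(C)CCC[C@@]23C)OO1
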